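**Total synthesis proposal for CNP0274383.1 by oxidative scission of a Birch-reduced podocarpane**

## Analysis of the target

- The target (40) is a briarane. A cyclohexane (ring A: C1, C10–C14) is fused through C1–C10 to a ten-membered carbocycle (C1–C10), and a γ-lactone (O7–C19(=O)–C17–C8) spans C7–C8.
- It has twelve stereocentres (1S,2R,6S,7R,8R,9R,10S,11R,12R,13S,14R,17R) and a Z C3=C4 alkene.
- In the usual planar drawing the C15 methyl on quaternary C1 is β and H10 is α. The C11 methyl and the C12 acetate are cis to C15, and the 13,14-epoxide lies on the opposite face.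
- In the medium ring the C2 and C9 acetoxy groups, the C6 chlorine, the lactone oxygen at C7 and the tertiary C8 hydroxyl are all α. The lactone is therefore trans-fused, C6–Cl and C7–O are cis, and the C17 methyl is cis to the C8 hydroxyl.
- Sensitive groups: a secondary allylic chloride next to the exocyclic methylene of a cross-conjugated 3,5(16)-diene, an epoxide, three acetates, and a β-hydroxy lactone open to retro-aldol cleavage and dehydration.
- The main difficulties are the ten-membered ring (entropy, transannular reactions) and the density of oxygenation around it.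
- The strategy rests on one feature. C2 and C7 are oxygenated carbons in a 1,6 relation across the ten-membered ring. A bond drawn between them gives two six-membered rings which, with ring A and C15, are the three rings of podocarpic acid (1), with the same configuration at C1 and C10.

## Retrosynthetic reasoning

**C6–Cl and the esters (40 ← 37).** The acetates at C9 and C12 are cut last (40 ← 39 ← 38), so that silyl ethers protect these oxygens through all base- and Lewis-acid-mediated steps. The C6–Cl bond is cut next (38 ← 37). An allylic alcohol with an exocyclic methylene can be displaced with inversion, so the chloride configuration follows from a C6 alcohol of opposite configuration. The allylic chloride then meets only two mild steps.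

**C2 stereocentre and C3=C4 (36 ← 33).** The C2–H bond is cut to dienone 34 (36 ← 35 ← 34), because a ketone flanked by quaternary C1 is a clear case for reagent-controlled reduction. The C3=C4 bond is traced to silyl enol ether 33. C2 can enolise only toward C3, so the position of the new alkene is fixed by structure.

**Exocyclic methylene, C6 oxygen and ring A epoxide (33 ← 31).** The C5=C16/C6–O array is an isomerised trisubstituted epoxide (33 ← 32). The epoxide comes from the C5=C6 alkene of 31, and the same oxidation installs the ring A epoxide. Both epoxidations are placed before the diene exists, since no oxidant would later tell the ring A alkene from the diene.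

**Lactone (30 ← 27 + 28).** The C8–C17 bond is cut to an enolate adding to a C8 ketone. Tethering that enolate to O7 (29) makes the addition intramolecular and forms the quaternary carbinol and C17 in one step. The three lactone carbons come from acyl bromide 28.

**Oxygen pattern at C7/C8 (27 ← 23).** The lactone needs C7–OH next to a C8 ketone, whereas ring scission leaves the ketone at C7 and a methylene at C8. The transposition is traced to a C7=C8 silyl enol ether 24 (27 ← 26 ← 25 ← 24). Adding H–B across it puts hydrogen on C7 and oxygen on C8, and keeps the two oxygens differentiated. The enol ether comes from kinetic α′-deprotonation of enone 23; this is the reason the alkene is first moved to C5=C6.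

**Conjugation and temporary masking of C2 (23 ← 20).** The C4=C5 alkene of 20 is moved into conjugation with the C7 ketone through a dienamine, which only the unhindered C7 carbonyl can form. While C7 is so protected the C2 ketone is reduced, which keeps it out of the enolate and borane chemistry; it is re-oxidised in 31.

**Key disconnection (20 ← 17).** Joining C2 to C7 by a double bond converts the cyclodecenedione 20 into hexahydrophenanthrene 17. Forward, cleavage of the tetrasubstituted ring-fusion alkene delivers the ten-membered ring without any macrocyclisation and places carbonyls on the two carbons that must be oxygenated. The reaction must select this alkene over the trisubstituted one and over the ring A alkene.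

**Diene and ring A (17 ← 9).** 17 is the silyl ether of 16, the dissolving-metal reduction product of arene 15; the substitution pattern of the arene dictates the diene. The ring A alkene (the later epoxide) is put in before this reduction (15 ← 14 ← 13). Introducing it late would require telling C12 from C9 and would expose the epimerisable C11 centre in a polyfunctional intermediate. The C11 methyl and C12 oxygen are traced through enone 12 and alcohol 11 to exocyclic alkene 10, the decarboxylation product of acid 9. In this way the carboxyl group of the starting acid becomes the handle for both centres.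

**C9 oxygen and the aromatic ring (9 ← 1).** The C9 oxygen (C6 of the podocarpane) is placed α to a temporary benzylic ketone (7 ← 6 ← 5 ← 4), where it is the thermodynamic epimer. The aryl methyl that becomes C16 is traced to an ortho-formyl group, and the phenol that directs the formylation is removed reductively (4 ← 3 ← 2 ← 1). Every operation before the key step is a standard transformation on a rigid tricycle, so the risk is concentrated in the scission.

## Alternatives that were turned down

**Alternative 1:** The ten-membered ring is cut at C5–C6 and C7–O. Forward, a nitrile oxide at C5 adds to a vinyl group on C8 and closes the carbocycle as the isoxazoline-bridged A1.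
- For: two bonds and the C7 oxygen form in one step. Reductive N–O cleavage would give a C5 ketone for methylenation and a C6 methylene for chlorination. The acetates, epoxide and tertiary alcohol are already in place, so its endgame is shorter than the one proposed here.
- Against: the cycloaddition must close a ten-membered ring in the bridged mode against entropy and transannular strain; the fused regiochemistry is the normal outcome for tethers of this length. The open-chain precursor must already hold C1, C2, C8, C9, C10, C17 and all of ring A, built with no rigid template. The sensitive epoxide and esters must survive nitrile oxide generation.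
- Comparison: the chosen route gives up the short endgame but obtains the ring without a ring-closing event, and takes C1 and C10 from the chiral pool.

**Alternative 2:** Ring A is cut at C10–C11 and C1–C14. Forward, a catalytic asymmetric Diels–Alder reaction gives cyclohexene A2 with C1, C10 and C11 set.
- For: on ring A this is stronger than the chosen route. The quaternary centre and its two neighbours arise in one enantioselective step, and the C12 oxygen is present as a silyl enol ether, against roughly ten degradative steps here.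
- Against: it solves only ring A. The ten-membered ring, the lactone and eight further stereocentres remain, and a separate medium-ring closure is still needed. The cis relation of the C11 and C15 methyls also depends on a hindered trisubstituted dienophile reacting in the right endo sense.
- Comparison: the chosen route is longer for ring A, but the same starting material also supplies the carbons of the ten-membered ring, already joined.

**Alternative 3:** The lactone is cut at C7–C19 and C8–C17. Forward, methylchloroketene A4 adds across a C7=C8 silyl enol ether of the complete ten-membered ring to give cyclobutanone A3, which ring expansion by oxygen insertion would turn into the lactone.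
- For: all three lactone carbons and the C8 oxygen arrive in one step. This is more direct than the five steps spent on the lactone here.
- Against: it is an endgame, not a ring synthesis; the fully functionalised medium ring must come from elsewhere. The trans fusion requires a ring-trans enol ether. The ketene and the later peracid must discriminate against the diene. The C6 chloride is asked to survive dechlorination at C17.
- Comparison: the chosen route forms the lactone before the diene and chloride exist, on an intermediate whose ring comes from the scission.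

Key step: step 16

## Remarks before the steps

- Tricyclic compounds carry podocarpane numbering; the seco compounds and the target carry briarane numbering (podocarpane C10, C5, C4, C3, C2, C1, C6, C7, C8, C9, C11–C14 become briarane C1, C10, C11, C12, C13, C14, C9, C8, C7, C2, C3–C6). α/β refer to the planar drawing with the angular methyl β.
- The C2 carbinol of 22–30 is a temporary mask removed in step 24. Its configuration is not controlled and is left open in the SMILES.
- Acyl bromide 28 is used as the racemate, so the bromine-bearing carbon of 29 is undefined; it becomes an enolate in step 23.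
- Alcohol 11 is drawn as the expected axial 3α epimer; either epimer gives 12.
- The ring double bonds of 21, 22, 24 and 33 that are formed by enolisation are drawn ring-cis.

## Route

Step 1
Reactants: 1 podocarpic acid
Product: 2 13-formylpodocarpic acid (13-formyl-12-hydroxypodocarpa-8,11,13-trien-19-oic acid)
Conditions: MgCl2, Et3N, (CH2O)n, MeCN, reflux; aq. HCl
Reagents that add atoms: formaldehyde (as paraformaldehyde), C=O
Why: Magnesium-phenoxide-directed ortho-formylation (Casnati–Skattebøl reaction); C11 is blocked by the C1 methylene and the C10 methyl, so the formyl group, the future C16, should enter at C13, and the hindered carboxylate is a spectator.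

Step 2
Reactants: 2 13-formylpodocarpic acid
Product: 3 13-formyl-12-(1-phenyl-1H-tetrazol-5-yloxy)podocarpa-8,11,13-trien-19-oic acid
Conditions: 5-chloro-1-phenyl-1H-tetrazole, K2CO3, DMF, 25 °C; aq. HCl
Reagents that add atoms: 5-chloro-1-phenyl-1H-tetrazole, Clc1nnnn1-c1ccccc1
Why: Nucleophilic aromatic substitution by the phenoxide gives the aryl tetrazolyl ether needed for reductive removal of the phenol oxygen; the neopentyl carboxylate is far less nucleophilic.

Step 3
Reactants: 3 the tetrazolyl ether
Product: 4 13-methylpodocarpa-8,11,13-trien-19-oic acid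
Conditions: H2 (4 atm), Pd/C, EtOH–AcOH, 45 °C
Reagents that add atoms: none
Why: Hydrogenolysis over Pd/C cleaves the aryl–oxygen bond of the tetrazolyl ether (Musliner–Gates deoxygenation) and, in the same operation, takes the aryl aldehyde through the benzylic alcohol to the methyl group.

Step 4
Reactants: 4 13-methylpodocarpa-8,11,13-trien-19-oic acid
Product: 5 13-methyl-7-oxopodocarpa-8,11,13-trien-19-oic acid
Conditions: CrO3, AcOH–H2O, 25 °C
Reagents that add atoms: chromium trioxide, O=[Cr](=O)=O
Why: Chromic acid benzylic oxidation; C7 is the only benzylic methylene (C10 is quaternary), and a ring methylene is oxidised faster than the aryl methyl group.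

Step 5
Reactants: 5 the 7-ketone
Product: 6 6α-hydroxy-13-methyl-7-oxopodocarpa-8,11,13-trien-19-oic acid
Conditions: KN(SiMe3)2 (2.2 equiv), THF, −78 °C; 2-(phenylsulfonyl)-3-phenyloxaziridine; NH4Cl
Reagents that add atoms: 2-(phenylsulfonyl)-3-phenyloxaziridine, O=S(=O)(N1OC1c1ccccc1)c1ccccc1
Why: Davis hydroxylation of the potassium enolate, which can form only toward C6; the β face is screened by the C10 methyl and the axial carboxylate, so oxygen should enter on the α face, and the equatorial 6α-alcohol is also the thermodynamic epimer next to the ketone.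

Step 6
Reactants: 6 the 6α-hydroxy ketone
Product: 7 6α-hydroxy-13-methylpodocarpa-8,11,13-trien-19-oic acid
Conditions: H2 (4 atm), Pd/C, EtOH, HCl (cat.), 40 °C
Reagents that add atoms: none
Why: Acid-assisted hydrogenolysis of the aryl ketone through the benzylic alcohol; the C6 hydroxyl is not benzylic and should be kept with its configuration.

Step 7
Reactants: 7 the 6α-hydroxy acid
Product: 9 6α-(tert-butyldimethylsilyloxy)-13-methylpodocarpa-8,11,13-trien-19-oic acid, via bis-silyl ester 8 (not isolated)
Conditions: t-BuMe2SiOTf (2.5 equiv), 2,6-lutidine, CH2Cl2, 0 °C; then K2CO3, MeOH–H2O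
Reagents that add atoms: tert-butyldimethylsilyl triflate, CC(C)(C)[Si](C)(C)OS(=O)(=O)C(F)(F)F
Why: Silylation of the hindered secondary alcohol with the silyl triflate; the silyl ester formed alongside is cleaved selectively by mild basic methanolysis.

Step 8
Reactants: 9 the silyloxy acid
Product: 10 6α-(tert-butyldimethylsilyloxy)-13-methyl-4-methylene-18,19-dinorpodocarpa-8,11,13-triene
Conditions: Pb(OAc)4, Cu(OAc)2·H2O (cat.), pyridine, benzene, 80 °C
Reagents that add atoms: none
Why: Kochi oxidative decarboxylation: the tertiary C4 radical is oxidised by divalent copper and loses a β-hydrogen preferentially from the unhindered methyl group, so the exocyclic alkene should be the main isomer; endocyclic isomers are removed on AgNO3-impregnated silica.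

Step 9
Reactants: 10 the exocyclic alkene
Product: 11 6α-(tert-butyldimethylsilyloxy)-13-methyl-4-methylene-18,19-dinorpodocarpa-8,11,13-trien-3α-ol
Conditions: SeO2 (cat.), t-BuOOH, CH2Cl2, 25 °C
Reagents that add atoms: tert-butyl hydroperoxide, CC(C)(C)OO (oxygen relayed through selenium dioxide, O=[Se]=O)
Why: Selenium dioxide allylic hydroxylation (ene reaction, then 2,3-sigmatropic shift) attacks the ring methylene C3 in preference to the ring-fusion methine C5; the configuration at C3 is irrelevant because the alcohol is oxidised next.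

Step 10
Reactants: 11 the allylic alcohol
Product: 12 6α-(tert-butyldimethylsilyloxy)-13-methyl-4-methylene-18,19-dinorpodocarpa-8,11,13-trien-3-one
Conditions: Dess–Martin periodinane, NaHCO3, CH2Cl2, 0 °C
Reagents that add atoms: none
Why: Buffered Dess–Martin oxidation gives the α-methylene ketone without migration of the double bond; it is used at once.

Step 11
Reactants: 12 the α-methylene ketone
Product: 13 6α-(tert-butyldimethylsilyloxy)-4β,13-dimethyl-18,19-dinorpodocarpa-8,11,13-trien-3-one (4α-H)
Conditions: H2 (1 atm), RhCl(PPh3)3 (cat.), benzene, 25 °C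
Reagents that add atoms: none
Why: Homogeneous hydrogenation of the unhindered 1,1-disubstituted alkene from the α face, the β face being shielded by the axial C10 methyl, puts hydrogen on C4α and sets the axial 4β-methyl (C11 of the target); neutral conditions avoid epimerisation, and an equatorial methyl would clash with the 6α-silyloxy group in any case.

Step 12
Reactants: 13 the 4β-methyl ketone
Product: 14 6α-(tert-butyldimethylsilyloxy)-4β,13-dimethyl-18,19-dinorpodocarpa-1,8,11,13-tetraen-3-one
Conditions: LiN(iPr)2, THF, −78 °C; then PhS(Cl)=N-t-Bu, −78 °C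
Reagents that add atoms: none
Why: Mukaiyama dehydrogenation: the kinetic enolate forms at the C2 methylene and not at the hindered C4 methine, attacks sulfur, and the adduct undergoes syn-elimination to the C1=C2 enone; C4 is not touched.

Step 13
Reactants: 14 the enone
Product: 15 6α-(tert-butyldimethylsilyloxy)-4β,13-dimethyl-18,19-dinorpodocarpa-1,8,11,13-tetraen-3β-ol
Conditions: NaBH4, CeCl3·7H2O, MeOH, −78 °C
Reagents that add atoms: none
Why: Luche 1,2-reduction; hydride should add from the α face, away from the axial 4β and 10β methyl groups, giving the 3β-alcohol (C12 of the target).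

Step 14
Reactants: 15 the aryl allylic alcohol
Product: 16 6α-(tert-butyldimethylsilyloxy)-4β,13-dimethyl-18,19-dinorpodocarpa-1,8,12-trien-3β-ol
Conditions: Li, NH3(l), THF, t-BuOH, −33 °C; NH4Cl
Reagents that add atoms: none
Why: Birch reduction; protonation at the two unsubstituted, para-related carbons C11 and C14 keeps all three alkyl-bearing carbons on double bonds, so the 8(9),12-diene should form without new stereocentres. The allylic alcohol travels as its lithium alkoxide, which is not a leaving group, and the isolated alkene and silyl ether are inert.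

Step 15
Reactants: 16 the diene alcohol
Product: 17 3β,6α-bis(tert-butyldimethylsilyloxy)-4β,13-dimethyl-18,19-dinorpodocarpa-1,8,12-triene
Conditions: t-BuMe2SiOTf, 2,6-lutidine, CH2Cl2, −78 °C
Reagents that add atoms: tert-butyldimethylsilyl triflate, CC(C)(C)[Si](C)(C)OS(=O)(=O)C(F)(F)F
Why: Silylation of the hindered allylic alcohol with the silyl triflate at low temperature; the skipped diene is stable to the buffered conditions.

Step 16
Reactants: 17 the hexahydrophenanthrene triene
Product: 20 9α,12β-bis(tert-butyldimethylsilyloxy)-1β,5,11β-trimethylbicyclo[8.4.0]tetradeca-4Z,13-diene-2,7-dione, via 8α,9α-epoxide 18 (not isolated), via 8β,9α-diol 19 (not isolated)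
Conditions: m-CPBA (1.0 equiv), NaHCO3, CH2Cl2, −40 °C; then HClO4 (0.05 M), THF–H2O, 0 °C; then Pb(OAc)4, pyridine–benzene, 25 °C
Reagents that add atoms: m-chloroperbenzoic acid, O=C(OO)c1cccc(Cl)c1; water, O
Why: The peracid transfers oxygen in a concerted electrophilic step to the most electron-rich alkene, the tetrasubstituted C8=C9 ring-fusion bond, from its α face; one equivalent at low temperature should leave the trisubstituted C12=C13 alkene and the neopentyl, allylically deactivated C1=C2 alkene untouched. Dilute acid opens the tetrasubstituted epoxide by backside attack of water to the trans-diaxial diol 19. That diol cannot form a cyclic periodate, so the cleavage uses Pb(OAc)4 in pyridine, which breaks anti-periplanar ring-fusion glycols through an open tetravalent-lead alkoxide (Criegee glycol cleavage). The closest known reactions are the peracid epoxidation of the central alkene of Birch-derived 1,4,5,8-tetrahydronaphthalenes and the lead tetraacetate cleavage of trans-decalin-9,10-diol to cyclodecane-1,6-dione. No ring is closed by bond formation: scission of the bond shared by the two six-membered rings merges them into the ten-membered ring, and the former alkene carbons emerge as the C2 and C7 ketones. No stereocentre is created, and the existing ones are not α to an enolisable position of the new ketones (C1 is quaternary). The step needs site selectivity among three alkenes, which the substitution pattern (tetra > tri > deactivated cis-di) should provide, and it needs the 1,6-diketone to escape transannular aldol reaction, so 20 is taken into step 17 without delay.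

Step 17
Reactants: 20 the cyclodecenedione
Product: 23 2-hydroxy-9α,12β-bis(tert-butyldimethylsilyloxy)-1β,5,11β-trimethylbicyclo[8.4.0]tetradeca-5Z,13-dien-7-one, via dienamine ketone 21 (not isolated), via dienamine alcohol 22 (not isolated)
Conditions: pyrrolidine, benzene, 4 Å sieves, 25 °C; evaporate; LiAlH4, THF, −20 °C; then AcOH–NaOAc–H2O, MeOH, 25 °C
Reagents that add atoms: none
Why: Only the unhindered C7 ketone condenses with pyrrolidine, as the conjugated 4,6-dienamine (the classical dienamine protection of unsaturated ketones), which is inert to hydride; LiAlH4 then reduces the neopentyl C2 ketone. Buffered hydrolysis protonates the dienamine at C4 and releases the conjugated enone with the C5=C6 bond.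

Step 18
Reactants: 23 the hydroxy enone
Product: 24 bis(triethylsilyl) compound: 2-triethylsilyloxy, 7-triethylsilyloxy-5Z,7(8),13-triene, 9α,12β-bis(tert-butyldimethylsilyloxy)
Conditions: LiN(iPr)2 (3.2 equiv), THF, −78 °C; Et3SiCl, Et3N, −78 → 0 °C
Reagents that add atoms: chlorotriethylsilane, CC[Si](Cl)(CC)CC
Why: Kinetic deprotonation of the enone at the α′ carbon C8 gives the cross-conjugated enolate, which is trapped on oxygen as the silyl dienol ether; the same reagent silylates the C2 alkoxide.

Step 19
Reactants: 24 the silyl dienol ether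
Product: 25 8β-hydroxy-2,7α-bis(triethylsilyloxy)-9α,12β-bis(tert-butyldimethylsilyloxy)-5Z,13-diene (7β-H)
Conditions: BH3·THF (1.2 equiv), THF, −20 → 0 °C; then NaOH, H2O2, 0 °C
Reagents that add atoms: hydrogen peroxide, OO
Why: Hydroboration of a silyl enol ether puts boron β to oxygen (C8) and hydrogen on the oxygen-bearing carbon (C7) in a syn addition; attack anti to the adjacent C9 silyloxy group should place H7 on the β face (7S). Oxidation gives the C8 alcohol while the C7 oxygen stays silylated, so the two oxygens are differentiated.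

Step 20
Reactants: 25 the C8 alcohol
Product: 26 8-oxo-2,7α-bis(triethylsilyloxy)-9α,12β-bis(tert-butyldimethylsilyloxy)-5Z,13-diene
Conditions: Dess–Martin periodinane, NaHCO3, CH2Cl2, 0 °C
Reagents that add atoms: none
Why: Dess–Martin oxidation of the only free alcohol; the buffered, non-basic conditions should neither epimerise C7 nor move the C5=C6 bond.

Step 21
Reactants: 26 the α-silyloxy ketone
Product: 27 2,7α-dihydroxy-8-oxo-9α,12β-bis(tert-butyldimethylsilyloxy)-5Z,13-diene
Conditions: HF·pyridine, pyridine, THF, 0 °C
Reagents that add atoms: none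
Why: Triethylsilyl ethers are cleaved by buffered HF·pyridine much faster than the secondary tert-butyldimethylsilyl ethers; the α-ketol is kept away from base, which would drive the ketol shift.

Step 22
Reactants: 27 the diol ketone, 28 2-bromopropanoyl bromide
Product: 29 7α-(2-bromopropanoyloxy)-2-hydroxy-8-oxo-9α,12β-bis(tert-butyldimethylsilyloxy)-5Z,13-diene
Conditions: pyridine, CH2Cl2, −40 °C
Reagents that add atoms: 2-bromopropanoyl bromide (28), CC(Br)C(Br)=O
Why: Acylation of the C7 hydroxyl; the C2 hydroxyl is neopentyl (next to quaternary C1) and should not react with one equivalent at low temperature.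

Step 23
Reactants: 29 the bromo ester
Product: 30 γ-lactone (O7–C19(=O)–C17(CH3)–C8): 2,8α-dihydroxy, 17β-H, 9α,12β-bis(tert-butyldimethylsilyloxy), 5Z,13-diene
Conditions: SmI2 (2.5 equiv), THF, −78 °C; NH4Cl
Reagents that add atoms: none
Why: Intramolecular Reformatsky reaction: SmI2 reduces the carbon–bromine bond far faster than it attacks the ketone, and the trivalent-samarium ester enolate adds to the adjacent C8 carbonyl to close the five-membered lactone. The tether holds C17 syn to O7; the ring torsion C6–C7–C8–C9 should stay anti in the chelated transition state, which puts the new hydroxyl trans to H7 (8S, trans-fused lactone). The C17 methyl should lie away from C9 (17R), which is also the stable arrangement of this epimerisable centre.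

Step 24
Reactants: 30 the hydroxy lactone
Product: 31 2-oxo lactone: 8α-hydroxy, 9α,12β-bis(tert-butyldimethylsilyloxy), 5Z,13-diene
Conditions: Dess–Martin periodinane, NaHCO3, CH2Cl2, 25 °C
Reagents that add atoms: none
Why: Dess–Martin oxidation regenerates the C2 ketone; the tertiary C8 alcohol cannot be oxidised.

Step 25
Reactants: 31 the keto lactone diene
Product: 32 bis-epoxide: 5β,6β-epoxide and 13α,14α-epoxide, 2-oxo, 8α-hydroxy, 9α,12β-bis(tert-butyldimethylsilyloxy)
Conditions: dimethyldioxirane (excess), acetone–CH2Cl2, 0 → 25 °C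
Reagents that add atoms: dimethyldioxirane, CC1(C)OO1
Why: Dimethyldioxirane epoxidises both isolated alkenes without Baeyer–Villiger oxidation of the ketone. In ring A it should add anti to the C15 and C20 methyl groups and the 12β-silyloxy group; at C5=C6 it should add anti to the allylic lactone oxygen, in line with the trans selectivity of peroxide reagents toward medium-ring cis-cycloalkenyl alcohol derivatives.

Step 26
Reactants: 32 the bis-epoxide
Product: 33 tris(triethylsilyl) compound: 2-triethylsilyloxy-2(3)-ene, 5(16)-ene, 6β- and 8α-triethylsilyloxy, 13α,14α-epoxide, 9α,12β-bis(tert-butyldimethylsilyloxy)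
Conditions: Et3SiOTf (5 equiv), 2,6-lutidine, CH2Cl2, −78 °C; then DBU, −78 → 25 °C
Reagents that add atoms: triethylsilyl triflate, CC[Si](CC)(CC)OS(=O)(=O)C(F)(F)F
Why: Silyl-triflate-mediated isomerisation of an epoxide to an allyl silyl ether: the activated trisubstituted epoxide ionises at tertiary C5 and the base removes a proton from the unhindered C16 methyl, giving the exocyclic alkene with the C6 oxygen silylated. The ring A epoxide, whose carbons are neopentyl or next to the silyloxy carbon, should not ionise. The C2 ketone becomes its silyl enol ether (only C3 can enolise) and the tertiary alcohol is capped.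

Step 27
Reactants: 33 the silyl enol ether
Product: 34 cross-conjugated dienone: 2-oxo-3Z,5(16)-diene, 6β- and 8α-triethylsilyloxy, 13α,14α-epoxide, 9α,12β-bis(tert-butyldimethylsilyloxy)
Conditions: Pd(OAc)2 (1.2 equiv), MeCN, 25 °C
Reagents that add atoms: none
Why: Saegusa–Ito oxidation: the divalent-palladium enolate undergoes syn β-hydride elimination of H4. In the ten-membered ring, which already holds the trans-fused lactone, only the cis C3=C4 geometry should be attainable, and the allyl silyl ether is not ionised by palladium.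

Step 28
Reactants: 34 the dienone
Product: 35 (2R)-allylic alcohol: 2α-hydroxy-3Z,5(16)-diene, otherwise as 34
Conditions: (S)-1-methyl-3,3-diphenyltetrahydro-1H,3H-pyrrolo[1,2-c][1,3,2]oxazaborole (1 equiv), catecholborane, toluene, −78 °C
Reagents that add atoms: none
Why: Corey–Bakshi–Shibata reduction under reagent control: with quaternary C1 as the large and the cis-vinyl group as the small substituent, the (S)-oxazaborolidine should deliver hydride to the face that gives the 2R alcohol. Catecholborane at −78 °C reduces the ketone 1,2 and leaves alkenes, lactone and epoxide alone.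

Step 29
Reactants: 35 the allylic alcohol
Product: 36 2α-acetate of 35
Conditions: Ac2O, pyridine, DMAP (cat.), CH2Cl2, 0 °C
Reagents that add atoms: acetic anhydride, CC(=O)OC(C)=O
Why: Standard acetylation of the only free hydroxyl.

Step 30
Reactants: 36 the acetate
Product: 37 6β-alcohol: 2α-acetoxy, 6β-hydroxy, 8α-triethylsilyloxy, 9α,12β-bis(tert-butyldimethylsilyloxy), 13α,14α-epoxide, 3Z,5(16)-diene
Conditions: pyridinium p-toluenesulfonate, MeOH–CH2Cl2, 0 °C
Reagents that add atoms: none
Why: Acid-catalysed methanolysis removes the secondary allylic triethylsilyl ether; the tertiary triethylsilyl ether and the secondary tert-butyldimethylsilyl ethers react far more slowly, and the conditions are too mild for the epoxide.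

Step 31
Reactants: 37 the 6β-alcohol
Product: 38 6α-chloride (6S), otherwise as 37
Conditions: PPh3, hexachloroacetone, CH2Cl2, 0 °C
Reagents that add atoms: hexachloroacetone, ClC(Cl)(Cl)C(=O)C(Cl)(Cl)Cl
Why: Appel-type chlorination with hexachloroacetone and PPh3, which converts secondary allylic alcohols into chlorides by direct SN2 displacement with inversion and little allylic transposition; ionisation is disfavoured by the adjacent oxygen-bearing C7.

Step 32
Reactants: 38 the chloride
Product: 39 triol: 2α-acetoxy-6α-chloro-8α,9α,12β-trihydroxy-13α,14α-epoxide, 3Z,5(16)-diene lactone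
Conditions: Et3N·3HF, MeCN, 40 °C
Reagents that add atoms: none
Why: Fluoride cleavage of the three remaining silyl ethers with the weakly acidic, weakly nucleophilic amine–HF complex, chosen to spare the allylic chloride, the epoxide and the acetate.

Step 33
Reactants: 39 the triol
Product: 40 the target, CNP0274383.1
Conditions: Ac2O, pyridine, DMAP (cat.), 0 → 25 °C
Reagents that add atoms: acetic anhydride, CC(=O)OC(C)=O
Why: Acetylation of the two secondary alcohols (C9, C12); the tertiary C8 hydroxyl, flanked by C9 and the lactone, should not be acylated under these conditions and stays free as in the target.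

## Compound list

1 | podocarpic acid | C[C@]1(C(O)=O)CCC[C@]2(C)c3cc(O)ccc3CC[C@@H]12 | starting material
2 | 13-formylpodocarpic acid | C[C@]1(C(O)=O)CCC[C@]2(C)c3cc(O)c(C=O)cc3CC[C@@H]12 | intermediate
3 | 13-formyl-12-(1-phenyl-1H-tetrazol-5-yloxy)podocarpa-8,11,13-trien-19-oic acid | C[C@]1(C(O)=O)CCC[C@]2(C)c3cc(Oc4nnnn4-c4ccccc4)c(C=O)cc3CC[C@@H]12 | intermediate
4 | 13-methylpodocarpa-8,11,13-trien-19-oic acid | C[C@]1(C(O)=O)CCC[C@]2(C)c3ccc(C)cc3CC[C@@H]12 | intermediate
5 | 13-methyl-7-oxopodocarpa-8,11,13-trien-19-oic acid | C[C@]1(C(O)=O)CCC[C@]2(C)c3ccc(C)cc3C(=O)C[C@@H]12 | intermediate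
6 | 6α-hydroxy-13-methyl-7-oxopodocarpa-8,11,13-trien-19-oic acid | C[C@]1(C(O)=O)CCC[C@]2(C)c3ccc(C)cc3C(=O)[C@H](O)[C@@H]12 | intermediate
7 | 6α-hydroxy-13-methylpodocarpa-8,11,13-trien-19-oic acid | C[C@]1(C(O)=O)CCC[C@]2(C)c3ccc(C)cc3C[C@H](O)[C@@H]12 | intermediate
8 | tert-butyldimethylsilyl 6α-(tert-butyldimethylsilyloxy)-13-methylpodocarpa-8,11,13-trien-19-oate | C[C@]1(C(=O)O[Si](C)(C)C(C)(C)C)CCC[C@]2(C)c3ccc(C)cc3C[C@H](O[Si](C)(C)C(C)(C)C)[C@@H]12 | intermediate
9 | 6α-(tert-butyldimethylsilyloxy)-13-methylpodocarpa-8,11,13-trien-19-oic acid | C[C@]1(C(O)=O)CCC[C@]2(C)c3ccc(C)cc3C[C@H](O[Si](C)(C)C(C)(C)C)[C@@H]12 | intermediate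
10 | 6α-(tert-butyldimethylsilyloxy)-13-methyl-4-methylene-18,19-dinorpodocarpa-8,11,13-triene | C=C1CCC[C@]2(C)c3ccc(C)cc3C[C@H](O[Si](C)(C)C(C)(C)C)[C@@H]12 | intermediate
11 | 3α-hydroxy derivative of 10 | C=C1[C@H](O)CC[C@]2(C)c3ccc(C)cc3C[C@H](O[Si](C)(C)C(C)(C)C)[C@@H]12 | intermediate
12 | 3-oxo derivative of 10 (α-methylene ketone) | C=C1C(=O)CC[C@]2(C)c3ccc(C)cc3C[C@H](O[Si](C)(C)C(C)(C)C)[C@@H]12 | intermediate
13 | 6α-(tert-butyldimethylsilyloxy)-4β,13-dimethyl-18,19-dinorpodocarpa-8,11,13-trien-3-one | C[C@H]1C(=O)CC[C@]2(C)c3ccc(C)cc3C[C@H](O[Si](C)(C)C(C)(C)C)[C@@H]12 | intermediate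
14 | 6α-(tert-butyldimethylsilyloxy)-4β,13-dimethyl-18,19-dinorpodocarpa-1,8,11,13-tetraen-3-one | C[C@H]1C(=O)C=C[C@]2(C)c3ccc(C)cc3C[C@H](O[Si](C)(C)C(C)(C)C)[C@@H]12 | intermediate
15 | 6α-(tert-butyldimethylsilyloxy)-4β,13-dimethyl-18,19-dinorpodocarpa-1,8,11,13-tetraen-3β-ol | C[C@H]1[C@@H](O)C=C[C@]2(C)c3ccc(C)cc3C[C@H](O[Si](C)(C)C(C)(C)C)[C@@H]12 | intermediate
16 | 6α-(tert-butyldimethylsilyloxy)-4β,13-dimethyl-18,19-dinorpodocarpa-1,8,12-trien-3β-ol | C[C@H]1[C@@H](O)C=C[C@]2(C)C3=C(CC(C)=CC3)C[C@H](O[Si](C)(C)C(C)(C)C)[C@@H]12 | intermediate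
17 | 3β,6α-bis(tert-butyldimethylsilyloxy)-4β,13-dimethyl-18,19-dinorpodocarpa-1,8,12-triene (key-step precursor) | C[C@H]1[C@@H](O[Si](C)(C)C(C)(C)C)C=C[C@]2(C)C3=C(CC(C)=CC3)C[C@H](O[Si](C)(C)C(C)(C)C)[C@@H]12 | intermediate
18 | 8α,9α-epoxide of 17 | C[C@H]1[C@@H](O[Si](C)(C)C(C)(C)C)C=C[C@]2(C)[C@]34O[C@]3(CC(C)=CC4)C[C@H](O[Si](C)(C)C(C)(C)C)[C@@H]12 | intermediate
19 | 8β,9α-diol of 17 | C[C@H]1[C@@H](O[Si](C)(C)C(C)(C)C)C=C[C@]2(C)[C@]3(O)[C@](O)(CC(C)=CC3)C[C@H](O[Si](C)(C)C(C)(C)C)[C@@H]12 | intermediate
20 | 9α,12β-bis(tert-butyldimethylsilyloxy)-1β,5,11β-trimethylbicyclo[8.4.0]tetradeca-4Z,13-diene-2,7-dione (key-step product) | C/C1=C/CC(=O)[C@]2(C)[C@H]([C@@H](C)[C@@H](O[Si](C)(C)C(C)(C)C)C=C2)[C@@H](O[Si](C)(C)C(C)(C)C)CC(=O)C1 | intermediate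
21 | 7-(pyrrolidin-1-yl)-4,6-dienamine of 20 (2-ketone) | O=C1[C@]2(C)[C@H]([C@@H](C)[C@@H](O[Si](C)(C)C(C)(C)C)C=C2)[C@@H](O[Si](C)(C)C(C)(C)C)C/C(N3CCCC3)=C\C(C)=C/C1 | intermediate
22 | 2-hydroxy dienamine (C2 epimers) | OC1[C@]2(C)[C@H]([C@@H](C)[C@@H](O[Si](C)(C)C(C)(C)C)C=C2)[C@@H](O[Si](C)(C)C(C)(C)C)C/C(N3CCCC3)=C\C(C)=C/C1 | intermediate
23 | 2-hydroxy-5Z,13-dien-7-one (C2 epimers) | OC1[C@]2(C)[C@H]([C@@H](C)[C@@H](O[Si](C)(C)C(C)(C)C)C=C2)[C@@H](O[Si](C)(C)C(C)(C)C)CC(=O)/C=C(C)\CC1 | intermediate
24 | 2,7-bis(triethylsilyloxy)-5Z,7,13-triene (silyl dienol ether) | CC[Si](CC)(CC)OC1[C@]2(C)[C@H]([C@@H](C)[C@@H](O[Si](C)(C)C(C)(C)C)C=C2)[C@@H](O[Si](C)(C)C(C)(C)C)/C=C(O[Si](CC)(CC)CC)\C=C(C)/CC1 | intermediate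
25 | 8β-hydroxy-2,7α-bis(triethylsilyloxy)-5Z,13-diene | CC[Si](CC)(CC)OC1[C@]2(C)[C@H]([C@@H](C)[C@@H](O[Si](C)(C)C(C)(C)C)C=C2)[C@@H](O[Si](C)(C)C(C)(C)C)[C@H](O)[C@@H](O[Si](CC)(CC)CC)/C=C(C)\CC1 | intermediate
26 | 8-oxo-2,7α-bis(triethylsilyloxy)-5Z,13-diene | CC[Si](CC)(CC)OC1[C@]2(C)[C@H]([C@@H](C)[C@@H](O[Si](C)(C)C(C)(C)C)C=C2)[C@@H](O[Si](C)(C)C(C)(C)C)C(=O)[C@@H](O[Si](CC)(CC)CC)/C=C(C)\CC1 | intermediate
27 | 2,7α-dihydroxy-8-oxo-5Z,13-diene | OC1[C@]2(C)[C@H]([C@@H](C)[C@@H](O[Si](C)(C)C(C)(C)C)C=C2)[C@@H](O[Si](C)(C)C(C)(C)C)C(=O)[C@@H](O)/C=C(C)\CC1 | intermediate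
28 | 2-bromopropanoyl bromide | CC(Br)C(Br)=O | starting material
29 | 7α-(2-bromopropanoyloxy)-2-hydroxy-8-oxo-5Z,13-diene | OC1[C@]2(C)[C@H]([C@@H](C)[C@@H](O[Si](C)(C)C(C)(C)C)C=C2)[C@@H](O[Si](C)(C)C(C)(C)C)C(=O)[C@@H](OC(=O)C(C)Br)/C=C(C)\CC1 | intermediate
30 | trans-fused γ-lactone, 2,8α-dihydroxy-5Z,13-diene | OC1[C@]2(C)[C@H]([C@@H](C)[C@@H](O[Si](C)(C)C(C)(C)C)C=C2)[C@@H](O[Si](C)(C)C(C)(C)C)[C@]3(O)[C@@H](C)C(=O)O[C@H]3/C=C(C)\CC1 | intermediate
31 | 2-oxo lactone, 8α-hydroxy-5Z,13-diene | O=C1[C@]2(C)[C@H]([C@@H](C)[C@@H](O[Si](C)(C)C(C)(C)C)C=C2)[C@@H](O[Si](C)(C)C(C)(C)C)[C@]3(O)[C@@H](C)C(=O)O[C@H]3/C=C(C)\CC1 | intermediate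
32 | 5β,6β:13α,14α-bis-epoxide of 31 | O=C1[C@]2(C)[C@H]([C@@H](C)[C@@H](O[Si](C)(C)C(C)(C)C)[C@@H]4O[C@@H]42)[C@@H](O[Si](C)(C)C(C)(C)C)[C@]3(O)[C@@H](C)C(=O)O[C@H]3[C@@H]5O[C@]5(C)CC1 | intermediate
33 | 2-triethylsilyloxy-2-ene, 5(16)-ene, 6β,8α-bis(triethylsilyloxy), 13α,14α-epoxide | C=C1C/C=C(O[Si](CC)(CC)CC)\[C@]2(C)[C@H]([C@@H](C)[C@@H](O[Si](C)(C)C(C)(C)C)[C@@H]4O[C@@H]42)[C@@H](O[Si](C)(C)C(C)(C)C)[C@]3(O[Si](CC)(CC)CC)[C@@H](C)C(=O)O[C@H]3[C@@H]1O[Si](CC)(CC)CC | intermediate
34 | 2-oxo-3Z,5(16)-diene | C=C1/C=C\C(=O)[C@]2(C)[C@H]([C@@H](C)[C@@H](O[Si](C)(C)C(C)(C)C)[C@@H]4O[C@@H]42)[C@@H](O[Si](C)(C)C(C)(C)C)[C@]3(O[Si](CC)(CC)CC)[C@@H](C)C(=O)O[C@H]3[C@@H]1O[Si](CC)(CC)CC | intermediate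
35 | (2R)-2-hydroxy-3Z,5(16)-diene | C=C1/C=C\[C@@H](O)[C@]2(C)[C@H]([C@@H](C)[C@@H](O[Si](C)(C)C(C)(C)C)[C@@H]4O[C@@H]42)[C@@H](O[Si](C)(C)C(C)(C)C)[C@]3(O[Si](CC)(CC)CC)[C@@H](C)C(=O)O[C@H]3[C@@H]1O[Si](CC)(CC)CC | intermediate
36 | (2R)-2-acetate of 35 | C=C1/C=C\[C@@H](OC(C)=O)[C@]2(C)[C@H]([C@@H](C)[C@@H](O[Si](C)(C)C(C)(C)C)[C@@H]4O[C@@H]42)[C@@H](O[Si](C)(C)C(C)(C)C)[C@]3(O[Si](CC)(CC)CC)[C@@H](C)C(=O)O[C@H]3[C@@H]1O[Si](CC)(CC)CC | intermediate
37 | 6β-alcohol | C=C1/C=C\[C@@H](OC(C)=O)[C@]2(C)[C@H]([C@@H](C)[C@@H](O[Si](C)(C)C(C)(C)C)[C@@H]4O[C@@H]42)[C@@H](O[Si](C)(C)C(C)(C)C)[C@]3(O[Si](CC)(CC)CC)[C@@H](C)C(=O)O[C@H]3[C@@H]1O | intermediate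
38 | 6α-chloride | C=C1/C=C\[C@@H](OC(C)=O)[C@]2(C)[C@H]([C@@H](C)[C@@H](O[Si](C)(C)C(C)(C)C)[C@@H]4O[C@@H]42)[C@@H](O[Si](C)(C)C(C)(C)C)[C@]3(O[Si](CC)(CC)CC)[C@@H](C)C(=O)O[C@H]3[C@H]1Cl | intermediate
39 | 2-acetoxy-6-chloro-8,9,12-triol | C=C1/C=C\[C@@H](OC(C)=O)[C@]2(C)[C@H]([C@@H](C)[C@@H](O)[C@@H]4O[C@@H]42)[C@@H](O)[C@]3(O)[C@@H](C)C(=O)O[C@H]3[C@H]1Cl | intermediate
40 | CNP0274383.1 | C=C1/C=C\[C@@H](OC(C)=O)[C@]2(C)[C@H]([C@@H](C)[C@@H](OC(C)=O)[C@@H]3O[C@@H]32)[C@@H](OC(C)=O)[C@]2(O)[C@@H](C)C(=O)O[C@H]2[C@H]1Cl | target

## Step count and least certain steps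

Total: 33 steps. Longest linear sequence: 33 steps from 1; acyl bromide 28 enters in step 22.

**Step 16 (key step).**
- Most likely failure: loss of site selectivity in the oxygen transfer, with epoxidation of the unhindered trisubstituted alkene, because the ring-fusion alkene is electronically favoured but sterically shielded.
- Also possible: dehydration of the skipped-diene ring during the acid opening, which would re-aromatise it; slow cleavage of the anti glycol.
- Fallback (from 17, returning at 20): mask the competing alkene first. OsO4 (cat.) with N-methylmorpholine N-oxide should dihydroxylate the most accessible, trisubstituted alkene to the 12α,13α-diol F1. Ozonolysis (O3, CH2Cl2–MeOH, −78 °C; Me2S) then has only the deactivated ring A alkene as competitor and gives the dihydroxy cyclodecanedione F2. 1,1′-Thiocarbonyldiimidazole converts it into the cyclic thionocarbonate F3, and Corey–Winter olefination with P(OMe)3 restores the cis alkene and returns 20.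

**Step 19.**
- Most likely failure: borane adding to the conjugated C5=C6 bond or across the dienol ether in a 1,4 sense, or approaching syn to the C9 silyloxy group, because the enol ether is part of a diene.
- Fallback (from 24, returning at 29): replace hydroboration by oxidation and directed reduction. Rubottom oxidation (dimethyldioxirane, then acidic work-up) should give the 8β-hydroxy enone F4. Me4NBH(OAc)3 delivers hydride from the hydroxyl-bound boron to give the trans 7α,8β-diol F5. The allylic, less hindered C7 hydroxyl is acylated with 28 to the 7-(2-bromopropanoate) F6. Dess–Martin oxidation gives the 8-ketone F7, and HF·pyridine removes the C2 silyl group to return 29.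

**Step 23.**
- Most likely failure: aldol closure on the other face of the C8 carbonyl (cis-fused lactone, C8 epimer) if the ring prefers a syn-clinal C6–C7–C8–C9 torsion; or reductive loss of the C7 acyloxy group.
- Fallback (from 26, returning at 30): intermolecular addition, which attacks the carbonyl face opposite to that reached by the tethered enolate. The lithium enolate of ethyl propanoate (LiN(iPr)2, THF, −78 °C) adds anti to the C7 silyloxy group to give the β-hydroxy ester F8. HF·pyridine followed by pyridinium p-toluenesulfonate removes both triethylsilyl groups and closes the lactone to 30.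

**Step 26.**
- Most likely failure: loss of regiocontrol in the proton removal (endocyclic C4=C5 alkene), transannular capture of the C5 cation by the C2 carbonyl, or ionisation of the ring A epoxide, since the step runs through a cation.
- Fallback (from 32, returning at 33): a base-mediated syn-elimination with no cation. Diethylaluminium 2,2,6,6-tetramethylpiperidide (Et2Al(TMP), toluene, 0 °C) removes only the unhindered methyl proton and should give the 6β-hydroxy 5(16)-ene F9. Et3SiOTf with Et3N then forms the enol ether and the two silyl ethers of 33.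

**Step 27.**
- Most likely failure: β-hydride elimination through a conformer that gives the ring-trans enone, or palladium engaging the exocyclic alkene next to the allylic silyl ether.
- Fallback (from 33, returning at 34): selenoxide elimination. PhSeCl (CH2Cl2, −78 °C) reacts with the silyl enol ether to give the 3-phenylseleno ketone F10; oxidation with H2O2–pyridine at 0 °C triggers syn-elimination to 34.

## Further compounds

F1 | step 16 | 12α,13α-dihydroxy derivative of 17 | C[C@H]1[C@@H](O[Si](C)(C)C(C)(C)C)C=C[C@]2(C)C3=C(C[C@@](C)(O)[C@@H](O)C3)C[C@H](O[Si](C)(C)C(C)(C)C)[C@@H]12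
F2 | step 16 | 4,5-dihydroxy-13-ene-2,7-dione (briarane numbering) | C[C@]1(O)[C@@H](O)CC(=O)[C@]2(C)[C@H]([C@@H](C)[C@@H](O[Si](C)(C)C(C)(C)C)C=C2)[C@@H](O[Si](C)(C)C(C)(C)C)CC(=O)C1
F3 | step 16 | 4,5-cyclic thionocarbonate of F2 | C[C@]1(OC(=S)O3)[C@@H]3CC(=O)[C@]2(C)[C@H]([C@@H](C)[C@@H](O[Si](C)(C)C(C)(C)C)C=C2)[C@@H](O[Si](C)(C)C(C)(C)C)CC(=O)C1
F4 | step 19 | 8β-hydroxy-2-triethylsilyloxy-5Z,13-dien-7-one | CC[Si](CC)(CC)OC1[C@]2(C)[C@H]([C@@H](C)[C@@H](O[Si](C)(C)C(C)(C)C)C=C2)[C@@H](O[Si](C)(C)C(C)(C)C)[C@H](O)C(=O)/C=C(C)\CC1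
F5 | step 19 | 7α,8β-diol, 2-triethylsilyloxy-5Z,13-diene | CC[Si](CC)(CC)OC1[C@]2(C)[C@H]([C@@H](C)[C@@H](O[Si](C)(C)C(C)(C)C)C=C2)[C@@H](O[Si](C)(C)C(C)(C)C)[C@H](O)[C@@H](O)/C=C(C)\CC1
F6 | step 19 | 7α-(2-bromopropanoyloxy)-8β-hydroxy-2-triethylsilyloxy-5Z,13-diene | CC[Si](CC)(CC)OC1[C@]2(C)[C@H]([C@@H](C)[C@@H](O[Si](C)(C)C(C)(C)C)C=C2)[C@@H](O[Si](C)(C)C(C)(C)C)[C@H](O)[C@@H](OC(=O)C(C)Br)/C=C(C)\CC1
F7 | step 19 | 7α-(2-bromopropanoyloxy)-8-oxo-2-triethylsilyloxy-5Z,13-diene | CC[Si](CC)(CC)OC1[C@]2(C)[C@H]([C@@H](C)[C@@H](O[Si](C)(C)C(C)(C)C)C=C2)[C@@H](O[Si](C)(C)C(C)(C)C)C(=O)[C@@H](OC(=O)C(C)Br)/C=C(C)\CC1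
F8 | step 23 | ethyl 2-(8α-hydroxy-2,7α-bis(triethylsilyloxy)-5Z,13-dien-8-yl)propanoate | CC[Si](CC)(CC)OC1[C@]2(C)[C@H]([C@@H](C)[C@@H](O[Si](C)(C)C(C)(C)C)C=C2)[C@@H](O[Si](C)(C)C(C)(C)C)[C@](O)([C@@H](C)C(=O)OCC)[C@@H](O[Si](CC)(CC)CC)/C=C(C)\CC1
F9 | step 26 | 6β,8α-dihydroxy-2-oxo-5(16)-ene lactone, 13α,14α-epoxide | C=C1CCC(=O)[C@]2(C)[C@H]([C@@H](C)[C@@H](O[Si](C)(C)C(C)(C)C)[C@@H]4O[C@@H]42)[C@@H](O[Si](C)(C)C(C)(C)C)[C@]3(O)[C@@H](C)C(=O)O[C@H]3[C@@H]1O
F10 | step 27 | 3-phenylseleno-2-oxo-5(16)-ene, 6β,8α-bis(triethylsilyloxy) | C=C1CC([Se]c5ccccc5)C(=O)[C@]2(C)[C@H]([C@@H](C)[C@@H](O[Si](C)(C)C(C)(C)C)[C@@H]4O[C@@H]42)[C@@H](O[Si](C)(C)C(C)(C)C)[C@]3(O[Si](CC)(CC)CC)[C@@H](C)C(=O)O[C@H]3[C@@H]1O[Si](CC)(CC)CC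
A1 | alternative 1 | ten-membered carbocycle bridged by an isoxazoline across C5 and C7 | N1=C2/C=C\[C@@H](OC(C)=O)[C@]3(C)[C@H]([C@@H](C)[C@@H](OC(C)=O)[C@@H]4O[C@@H]43)[C@@H](OC(C)=O)[C@](O)([C@@H](C)C(=O)OC)[C@H](C2)O1
A2 | alternative 2 | ring A cyclohexene with C1 formyl and methyl, C10 ester, C11 methyl, C12 silyl enol ether | O=C[C@]1(C)[C@H]([C@@H](C)C(O[Si](C)(C)C(C)(C)C)=CC1)C(=O)OC
A3 | alternative 3 | trans-fused 2-chloro-2-methyl-3-silyloxycyclobutanone | C=C1/C=C\[C@@H](O[Si](C)(C)C(C)(C)C)[C@]2(C)[C@H]([C@@H](C)[C@@H](O[Si](C)(C)C(C)(C)C)[C@@H]3O[C@@H]32)[C@@H](O[Si](C)(C)C(C)(C)C)[C@]4(O[Si](C)(C)C)[C@@](Cl)(C)C(=O)[C@H]4C1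
A4 | alternative 3 | methylchloroketene | CC(Cl)=C=O
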